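G reacts in the first phase with X, E in the second phase refills X, and the G.X formed goes on to D.

    X ⇌ E, rate k1*([X] - [E]/K1) per volume of the first phase (K1 = 2.7, k1 = 1.1 min⁻¹)
    G + X → G.X (k2 = 0.93 L mol⁻¹ min⁻¹)
    G.X ⇌ Q, rate k3*([G.X] - [Q]/K3) per volume of the first phase (K3 = 0.46, k3 = 0.022 min⁻¹)
    G.X → D (k4 = 0.080 min⁻¹)
    G + G.X ⇌ G.G.X, settled at all times (K5 = 10 L mol⁻¹)

| flask | G | E | time | volume of the second phase over the first |
|---|---|---|---|---|
| north-west | 0.0050 M | 0.0190 M | 8.0 h | 0.25 |
| east | 0.010 M | 0.0190 M | 8.0 h | 0.25 |
| south | 0.020 M | 0.0190 M | 8.0 h | 0.25 |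
| north-east | 0.040 M | 0.0190 M | 8.0 h | 0.25 |

- in percentages every species weighs as the G in it: one G.G.X counts as two
- for G.X the Q and G.G.X are counted in
- in the second phase: E, Q; everything else is in the first
- charges count per volume of the first phase; a concentration in a rate is the amount of a species over the volume of its own phase; every rate counts per litre of the first phase
- in an amount of G.X, one G.G.X counts as one G.X
- the concentration of G.X that is asked is that of its free form alone
- "hardly changes" means that all values lie within two and a half points (for a concentration: within two and a half percent of the largest)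
- run time (north-west): 8.0 h

- [G.X] (only what is free in solution, in the first phase) at the end for north-west, east, south, north-east, in this order
- the course of these numbers from the first flask to the last (falls, then rises / falls all the way / rises all the way / rises, then falls / hardly changes)

Which numbers must be known well comes first, then the reckoning.

1. The transfer coefficient of X and E can be rough. At 1.1 min⁻¹ it is far faster than the draw on X even in north-east, 0.0372 min⁻¹, so X and E are taken at balance.
2. Q and G.G.X are side stores of G.X. Q holds 0.115 of free G.X at balance. G.G.X holds 0.050 at the start in north-west and 0.400 in north-east. Neither constant enters the reckoning below.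
3. The partition ratio and the volume ratio matter. They set φ, the share of the reagent standing as X, 0.597, and with it κ, φ times the rate constant of G + X, 0.555 L mol⁻¹ min⁻¹. κ sits in an exponent, which reaches 3.73 in north-west.
4. The constant of G.X → D matters one for one. The half-life of free G.X by that step is 0.14 h, short against 8.0 h, so free G.X is a resting state. Hence [G.X] = ρ[G][X], where ρ, the resting ratio, is the rate constant of G + X over that of G.X → D, 11.6 L mol⁻¹.
5. The limiting reagent is G in north-west and east , E in south and north-east . With the pool of G.X small, each G lost costs one reagent. With Δ the charge of E minus the charge of G, [X] = φ(Δ + [G]). Then d[G]/dt = −κ[G]([G] + Δ), and [G]/([G] + Δ) = (charged G/charged E)·exp(−κΔt).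
6. My reckoning gives [G] of 8.89 × 10⁻⁵ M, 4.52 × 10⁻⁴ M, 0.00367 M and 0.0210 M. So [G.X] is 8.69 × 10⁻⁶ M, 2.96 × 10⁻⁵ M, 6.81 × 10⁻⁵ M and 5.41 × 10⁻⁶ M: up, then down.

The forecast stands above these numbers , at 9.800 × 10⁻⁶ M, 3.200 × 10⁻⁵ M, 7.200 × 10⁻⁵ M and 6.900 × 10⁻⁶ M, with the course rises, then falls, holding that “Free G.X peaks near the flask where G and X are matched”.

The simulation gives 9.85 × 10⁻⁶ M, 3.25 × 10⁻⁵ M, 7.26 × 10⁻⁵ M and 7.04 × 10⁻⁶ M, and the course rises, then falls.

In north-east the conversion of G.X into D has the largest single effect on [G.X], though it is not told as the main reason: with that step taken away, [G.X] there ends at 0.0146 M instead of 7.04 × 10⁻⁶ M. ρ applied to the end readings of north-west, [G] 8.96 × 10⁻⁵ M and [X] 0.00841 M, gives 8.76 × 10⁻⁶ M against 9.85 × 10⁻⁶ M. In north-east, [G] 0.0210 M and [X] 2.32 × 10⁻⁵ M give 5.67 × 10⁻⁶ M against 7.04 × 10⁻⁶ M.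

The constants were set for the occasion; the rest is arithmetic.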